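**Retrosynthetic overview**
- The strategy rests on the C5–OH and C5''–OH groups, each peri to the C4 (C4'') carbonyl on ring A of a chromone; each C5 is the only C–H peri to its carbonyl, since C8a carries O1. Both C–O bonds are made last, by carbonyl-directed ruthenium-catalysed C–H oxygenation of diacetate 14.
- With these two oxygens absent, each ring A has a single oxygen ortho to its acyl carbon, so both pyranone closures and the position of the 6-aryloxy group are unambiguous.
- The diaryl ether (C6–O–aryl) comes from SNAr of the 5'-hydroxyl of acetophenone 4 (Elbs oxidation of 2) on 4-fluorobenzaldehyde; two Claisen–Schmidt condensations, the first with the aldehyde masked as an acetal, build bichalcone 11.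
- Ring order: both rings C close together in step 7 (I2/DMSO); no ring is formed afterwards. Benzyl ethers are then exchanged for acetates, the two 5-hydroxyls are installed, and the acetates are removed.

Key step: step 10

Remark: plain locants refer to the chromone carrying the 4-methoxyphenyl ring (unit 1), double-primed locants to the chromone on the phenoxy ring (unit 2); any exchange of a 7-acetate for a trifluoroacetate in step 10 is assumed harmless, since work-up and step 11 lead to the same phenols.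

**Step 1**
Reactants: 1 2',4'-dihydroxyacetophenone
Product: 2 1-[4-(benzyloxy)-2-hydroxyphenyl]ethanone
Conditions: BnBr (1.05 equiv), K2CO3, acetone, reflux
Reagents that add atoms: benzyl bromide, BrCc1ccccc1
Why: Williamson ether synthesis, in which the 2'-hydroxyl is hydrogen-bonded to the acetyl group and far less nucleophilic than the 4'-hydroxyl, so one equivalent of benzyl bromide should alkylate only O4'.

**Step 2**
Reactants: 2 1-[4-(benzyloxy)-2-hydroxyphenyl]ethanone
Product: 4 1-[4-(benzyloxy)-2,5-dihydroxyphenyl]ethanone, via potassium aryl sulfate 3 (not isolated)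
Conditions: K2S2O8, aq KOH, pyridine, 0 °C to rt; then 2 M HCl, 80 °C
Reagents that add atoms: potassium persulfate, [K+].[K+].[O-]S(=O)(=O)OOS(=O)(=O)[O-]
Why: Elbs persulfate oxidation, in which the phenoxide of 2 attacks a peroxide oxygen through the carbon para to O2' (C5', the only free para position and also ortho to the benzyloxy group), and warm dilute acid then cleaves the S–O bond of sulfate 3 without harming the benzyl ether or the ketone.

**Step 3**
Reactants: 4 1-[4-(benzyloxy)-2,5-dihydroxyphenyl]ethanone; 5 4-fluorobenzaldehyde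
Product: 6 4-[5-acetyl-2-(benzyloxy)-4-hydroxyphenoxy]benzaldehyde
Conditions: K2CO3 (1.2 equiv), DMF, 90 °C, N2
Reagents that add atoms: none
Why: Nucleophilic aromatic substitution (addition–elimination) at the fluoride para to the formyl group, in which the 5'-phenoxide is the free nucleophile while O2' is chelated to the acetyl group and hindered, and K2CO3 is too weak a base to drive an aldol condensation between the methyl ketone and the aldehyde.

**Step 4**
Reactants: 6 4-[5-acetyl-2-(benzyloxy)-4-hydroxyphenoxy]benzaldehyde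
Product: 7 1-{4-(benzyloxy)-5-[4-(dimethoxymethyl)phenoxy]-2-hydroxyphenyl}ethanone
Conditions: HC(OMe)3, MeOH, TsOH·H2O (cat.), rt; then Et3N
Reagents that add atoms: trimethyl orthoformate, COC(OC)OC; methanol, CO
Why: Acid-catalysed acetalisation with orthoformate as water scavenger, in which the aryl aldehyde is far more electrophilic than the chelated ortho-hydroxyaryl methyl ketone, so only the aldehyde is masked before the base-mediated condensation.

**Step 5**
Reactants: 7 1-{4-(benzyloxy)-5-[4-(dimethoxymethyl)phenoxy]-2-hydroxyphenyl}ethanone; 8 4-methoxybenzaldehyde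
Product: 10 4-{2-(benzyloxy)-4-hydroxy-5-[(E)-3-(4-methoxyphenyl)prop-2-enoyl]phenoxy}benzaldehyde, via acetal chalcone 9 (not isolated)
Conditions: KOH (aq), EtOH, rt, N2; then 1 M HCl, THF, rt
Reagents that add atoms: water, O
Why: Claisen–Schmidt condensation, in which the enolate of the methyl ketone adds to non-enolisable 4-methoxybenzaldehyde and E1cB loss of water gives the thermodynamically preferred E-enone, while the base-stable acetal keeps the substrate's own formyl group out of the condensation until the acidic work-up hydrolyses it.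

**Step 6**
Reactants: 10 4-{2-(benzyloxy)-4-hydroxy-5-[(E)-3-(4-methoxyphenyl)prop-2-enoyl]phenoxy}benzaldehyde; 2 1-[4-(benzyloxy)-2-hydroxyphenyl]ethanone
Product: 11 (E)-1-[4-(benzyloxy)-2-hydroxyphenyl]-3-(4-{2-(benzyloxy)-4-hydroxy-5-[(E)-3-(4-methoxyphenyl)prop-2-enoyl]phenoxy}phenyl)prop-2-en-1-one
Conditions: KOH (aq), EtOH/THF, 0 °C to rt, N2
Reagents that add atoms: none
Why: Second Claisen–Schmidt condensation, in which 2 holds the only enolisable methyl ketone and 10 the only aldehyde (the enone of 10 cannot form an enolate), so a single cross-condensation is possible and E1cB dehydration again gives the E-enone.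

**Step 7**
Reactants: 11 bichalcone
Product: 12 7-(benzyloxy)-6-{4-[7-(benzyloxy)-4-oxo-4H-chromen-2-yl]phenoxy}-2-(4-methoxyphenyl)-4H-chromen-4-one
Conditions: I2 (20 mol%), DMSO, 130 °C
Reagents that add atoms: none
Why: Iodine/DMSO oxidative cyclisation of 2'-hydroxychalcones, run at both enones at once, in which each ring A has one free hydroxyl ortho to its acyl carbon so each six-membered pyranone ring C can close only through that oxygen onto the β-carbon, and iodine with DMSO as terminal oxidant introduces the C2=C3 double bond without touching the benzyl ethers.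

**Step 8**
Reactants: 12 7,7''-di-O-benzyl-5,5''-dideoxycryptomerin A
Product: 13 7-hydroxy-6-[4-(7-hydroxy-4-oxo-4H-chromen-2-yl)phenoxy]-2-(4-methoxyphenyl)-4H-chromen-4-one
Conditions: H2 (1 atm), Pd/C (10% palladium on carbon), THF/MeOH, rt
Reagents that add atoms: none
Why: Catalytic hydrogenolysis of the two benzyl aryl ethers, whose benzylic C–O bonds are cleaved quickly at ambient pressure, whereas the C2=C3 bond of a flavone (a vinylogous ester conjugated to two arenes) and the diaryl ether are reduced far more slowly.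

**Step 9**
Reactants: 13 5,5''-dideoxycryptomerin A
Product: 14 7,7''-di-O-acetyl-5,5''-dideoxycryptomerin A
Conditions: Ac2O, pyridine, DMAP (cat.), rt
Reagents that add atoms: acetic anhydride, CC(=O)OC(C)=O
Why: DMAP-catalysed acetylation (nucleophilic acyl substitution) of the two unhindered phenols, the only nucleophilic groups in 13.

**Step 10**
Reactants: 14 7,7''-di-O-acetyl-5,5''-dideoxycryptomerin A
Product: 16 7,7''-di-O-acetylcryptomerin A, via bis(trifluoroacetate) 15 (not isolated)
Conditions: [RuCl2(p-cymene)]2 (10 mol%), PhI(OCOCF3)2 (4 equiv), TFA/TFAA, 80 °C; then H2O, THF, NaHCO3, rt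
Reagents that add atoms: [bis(trifluoroacetoxy)iodo]benzene, O=C(OI(OC(=O)C(F)(F)F)c1ccccc1)C(F)(F)F
Why: Trifluoroacetate-assisted concerted metalation–deprotonation by the divalent ruthenium p-cymene species bound to each C4 carbonyl oxygen cleaves C5–H and C5''–H to give five-membered ruthenacycles (Ru–C5–C4a–C4=O); PhI(OCOCF3)2 oxidises each to a tetravalent ruthenium trifluoroacetate, C–O reductive elimination gives aryl trifluoroacetate 15, and the aqueous work-up hydrolyses both trifluoroacetates to the hydrogen-bonded 5-hydroxyls of 16. The closest known reaction type is the ruthenium-catalysed ketone-directed ortho C–H hydroxylation of aryl ketones with this oxidant in TFA/TFAA, established for C5 of simple flavones and chromones and used here at two chromones of one molecule. No ring is closed and no stereocentre is formed; the two new bonds are C5–O and C5''–O. The step needs site selectivity for C5 and C5'' over every other aromatic C–H bond, and chelation secures it, because each C5 is the only C–H peri to a carbonyl (C8a carries O1, and C3–H would demand a four-membered metallacycle). It also needs chemoselectivity against arene oxidation by the trivalent iodine reagent: the 7-acetates and the chromone carbonyls lower the electron density of both rings A, and TFAA keeps each new phenol as its trifluoroacetate until work-up so that it is not oxidised further. The remaining risks are slow metalation at C5 of unit 1, which is flanked by the 6-aryloxy group, and attack of the oxidant on the methoxyphenyl and phenoxy rings.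

**Step 11**
Reactants: 16 7,7''-di-O-acetylcryptomerin A
Product: 17 Cryptomerin A
Conditions: K2CO3 (cat.), MeOH/THF, 0 °C to rt; then dilute HCl
Reagents that add atoms: none
Why: Base-catalysed transesterification (methanolysis) of the two aryl acetates, which as activated phenyl esters are cleaved at low temperature, conditions that leave the flavone rings, the diaryl ether, the methyl ether and the chelated 5-hydroxyls unchanged.

**Compound list**
1 | 2',4'-dihydroxyacetophenone | CC(=O)c1ccc(O)cc1O | starting material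
2 | 1-[4-(benzyloxy)-2-hydroxyphenyl]ethanone | CC(=O)c1ccc(OCc2ccccc2)cc1O | intermediate
3 | potassium 5-acetyl-2-(benzyloxy)-4-hydroxyphenyl sulfate | CC(=O)c1cc(OS(=O)(=O)[O-])c(OCc2ccccc2)cc1O.[K+] | intermediate
4 | 1-[4-(benzyloxy)-2,5-dihydroxyphenyl]ethanone | CC(=O)c1cc(O)c(OCc2ccccc2)cc1O | intermediate
5 | 4-fluorobenzaldehyde | O=Cc1ccc(F)cc1 | starting material
6 | 4-[5-acetyl-2-(benzyloxy)-4-hydroxyphenoxy]benzaldehyde | CC(=O)c1cc(Oc2ccc(C=O)cc2)c(OCc2ccccc2)cc1O | intermediate
7 | 1-{4-(benzyloxy)-5-[4-(dimethoxymethyl)phenoxy]-2-hydroxyphenyl}ethanone | CC(=O)c1cc(Oc2ccc(C(OC)OC)cc2)c(OCc2ccccc2)cc1O | intermediate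
8 | 4-methoxybenzaldehyde | COc1ccc(C=O)cc1 | starting material
9 | (E)-1-{4-(benzyloxy)-5-[4-(dimethoxymethyl)phenoxy]-2-hydroxyphenyl}-3-(4-methoxyphenyl)prop-2-en-1-one | COc1ccc(/C=C/C(=O)c2cc(Oc3ccc(C(OC)OC)cc3)c(OCc3ccccc3)cc2O)cc1 | intermediate
10 | 4-{2-(benzyloxy)-4-hydroxy-5-[(E)-3-(4-methoxyphenyl)prop-2-enoyl]phenoxy}benzaldehyde | COc1ccc(/C=C/C(=O)c2cc(Oc3ccc(C=O)cc3)c(OCc3ccccc3)cc2O)cc1 | intermediate
11 | (E)-1-[4-(benzyloxy)-2-hydroxyphenyl]-3-(4-{2-(benzyloxy)-4-hydroxy-5-[(E)-3-(4-methoxyphenyl)prop-2-enoyl]phenoxy}phenyl)prop-2-en-1-one | COc1ccc(/C=C/C(=O)c2cc(Oc3ccc(/C=C/C(=O)c4ccc(OCc5ccccc5)cc4O)cc3)c(OCc3ccccc3)cc2O)cc1 | intermediate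
12 | 7-(benzyloxy)-6-{4-[7-(benzyloxy)-4-oxo-4H-chromen-2-yl]phenoxy}-2-(4-methoxyphenyl)-4H-chromen-4-one | COc1ccc(-c2cc(=O)c3cc(Oc4ccc(-c5cc(=O)c6ccc(OCc7ccccc7)cc6o5)cc4)c(OCc4ccccc4)cc3o2)cc1 | intermediate
13 | 7-hydroxy-6-[4-(7-hydroxy-4-oxo-4H-chromen-2-yl)phenoxy]-2-(4-methoxyphenyl)-4H-chromen-4-one (5,5''-dideoxycryptomerin A) | COc1ccc(-c2cc(=O)c3cc(Oc4ccc(-c5cc(=O)c6ccc(O)cc6o5)cc4)c(O)cc3o2)cc1 | intermediate
14 | 7,7''-di-O-acetyl-5,5''-dideoxycryptomerin A | COc1ccc(-c2cc(=O)c3cc(Oc4ccc(-c5cc(=O)c6ccc(OC(C)=O)cc6o5)cc4)c(OC(C)=O)cc3o2)cc1 | intermediate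
15 | 7,7''-di-O-acetyl-5,5''-bis-O-(trifluoroacetyl)cryptomerin A | COc1ccc(-c2cc(=O)c3c(OC(=O)C(F)(F)F)c(Oc4ccc(-c5cc(=O)c6c(OC(=O)C(F)(F)F)cc(OC(C)=O)cc6o5)cc4)c(OC(C)=O)cc3o2)cc1 | intermediate
16 | 7,7''-di-O-acetylcryptomerin A | COc1ccc(-c2cc(=O)c3c(O)c(Oc4ccc(-c5cc(=O)c6c(O)cc(OC(C)=O)cc6o5)cc4)c(OC(C)=O)cc3o2)cc1 | intermediate
17 | Cryptomerin A | COc1ccc(-c2cc(=O)c3c(O)c(Oc4ccc(-c5cc(=O)c6c(O)cc(O)cc6o5)cc4)c(O)cc3o2)cc1 | target

**Totals**
Total step count: 11. Longest linear sequence: 11 steps (1 → 17); compound 2 enters a second time in step 6.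

**Steps most likely to fail**

Step 10. The second C–H metalation may stall at the crowded C5 of unit 1, between C4a and the aryloxy-bearing C6, and the trivalent iodine oxidant may degrade the methoxyphenyl and phenoxy rings. The fallback gives up late-stage oxygenation and carries both 5-oxygens from the start as benzyl ethers, which still leaves one free ortho hydroxyl per acetophenone. It sets out from 4-fluorobenzaldehyde 5 and comes back at Cryptomerin A 17. Commercially available 2',4'-bis(benzyloxy)-6'-hydroxyacetophenone F1 would undergo Elbs oxidation (K2S2O8, aq KOH, pyridine; then 2 M HCl) through potassium 3-acetyl-2,6-bis(benzyloxy)-4-hydroxyphenyl sulfate F2 to 1-[2,4-bis(benzyloxy)-3,6-dihydroxyphenyl]ethanone F3. SNAr with 5 (K2CO3, DMF) should give 4-[3-acetyl-2,6-bis(benzyloxy)-4-hydroxyphenoxy]benzaldehyde F4, and acetalisation the dimethyl acetal F5. Claisen–Schmidt condensation with 8 would give the acetal chalcone F6, hydrolysed on acidic work-up to the chalcone aldehyde F7. A second Claisen–Schmidt condensation with F1 would give the tetrabenzyl bichalcone F8, I2/DMSO the tetrabenzyl bis-flavone F9, and hydrogenolysis (H2, Pd/C) of all four benzyl ethers 17.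

Step 2. The persulfate oxidation may show low conversion and radical over-oxidation of the phenol, and the acid hydrolysis may partly remove the benzyl group. The fallback replaces direct hydroxylation by halogenation, borylation and oxidation; it sets out from 2 and comes back at 4. NBS in MeCN at 0 °C should brominate para to the hydroxyl to give 1-[4-(benzyloxy)-5-bromo-2-hydroxyphenyl]ethanone F10. Miyaura borylation (B2pin2, PdCl2(dppf), KOAc, dioxane, 90 °C) would give the pinacol boronate F11, and NaBO3·4H2O in THF/H2O at rt would oxidise the C–B bond to give 4.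

Step 6. The enolate of 2 may add in conjugate fashion to the enone already present in 10, and retro-aldol scrambling or a Cannizzaro reaction of the aldehyde may compete. The fallback closes ring C of unit 1 before the second condensation, so that no chalcone is exposed to the enolate; it sets out from 10 and comes back at 12. I2/DMSO at 130 °C should convert 10 into the flavone aldehyde 4-{[7-(benzyloxy)-2-(4-methoxyphenyl)-4-oxo-4H-chromen-6-yl]oxy}benzaldehyde F12. Claisen–Schmidt condensation with 2 (KOH, EtOH/THF, 0 °C to rt) would give the flavone chalcone F13, and a second I2/DMSO cyclisation 12.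

**Further compounds**
F1 | step 10 | 1-[2,4-bis(benzyloxy)-6-hydroxyphenyl]ethanone | CC(=O)c1c(O)cc(OCc2ccccc2)cc1OCc1ccccc1
F2 | step 10 | potassium 3-acetyl-2,6-bis(benzyloxy)-4-hydroxyphenyl sulfate | CC(=O)c1c(O)cc(OCc2ccccc2)c(OS(=O)(=O)[O-])c1OCc1ccccc1.[K+]
F3 | step 10 | 1-[2,4-bis(benzyloxy)-3,6-dihydroxyphenyl]ethanone | CC(=O)c1c(O)cc(OCc2ccccc2)c(O)c1OCc1ccccc1
F4 | step 10 | 4-[3-acetyl-2,6-bis(benzyloxy)-4-hydroxyphenoxy]benzaldehyde | CC(=O)c1c(O)cc(OCc2ccccc2)c(Oc2ccc(C=O)cc2)c1OCc1ccccc1
F5 | step 10 | 1-{2,4-bis(benzyloxy)-3-[4-(dimethoxymethyl)phenoxy]-6-hydroxyphenyl}ethanone | CC(=O)c1c(O)cc(OCc2ccccc2)c(Oc2ccc(C(OC)OC)cc2)c1OCc1ccccc1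
F6 | step 10 | (E)-1-{2,4-bis(benzyloxy)-3-[4-(dimethoxymethyl)phenoxy]-6-hydroxyphenyl}-3-(4-methoxyphenyl)prop-2-en-1-one | COc1ccc(/C=C/C(=O)c2c(O)cc(OCc3ccccc3)c(Oc3ccc(C(OC)OC)cc3)c2OCc2ccccc2)cc1
F7 | step 10 | 4-{2,6-bis(benzyloxy)-4-hydroxy-3-[(E)-3-(4-methoxyphenyl)prop-2-enoyl]phenoxy}benzaldehyde | COc1ccc(/C=C/C(=O)c2c(O)cc(OCc3ccccc3)c(Oc3ccc(C=O)cc3)c2OCc2ccccc2)cc1
F8 | step 10 | (E)-1-[2,4-bis(benzyloxy)-6-hydroxyphenyl]-3-(4-{2,6-bis(benzyloxy)-4-hydroxy-3-[(E)-3-(4-methoxyphenyl)prop-2-enoyl]phenoxy}phenyl)prop-2-en-1-one | COc1ccc(/C=C/C(=O)c2c(O)cc(OCc3ccccc3)c(Oc3ccc(/C=C/C(=O)c4c(O)cc(OCc5ccccc5)cc4OCc4ccccc4)cc3)c2OCc2ccccc2)cc1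
F9 | step 10 | 5,7-bis(benzyloxy)-6-{4-[5,7-bis(benzyloxy)-4-oxo-4H-chromen-2-yl]phenoxy}-2-(4-methoxyphenyl)-4H-chromen-4-one | COc1ccc(-c2cc(=O)c3c(OCc4ccccc4)c(Oc4ccc(-c5cc(=O)c6c(OCc7ccccc7)cc(OCc7ccccc7)cc6o5)cc4)c(OCc4ccccc4)cc3o2)cc1
F10 | step 2 | 1-[4-(benzyloxy)-5-bromo-2-hydroxyphenyl]ethanone | CC(=O)c1cc(Br)c(OCc2ccccc2)cc1O
F11 | step 2 | 1-[4-(benzyloxy)-2-hydroxy-5-(4,4,5,5-tetramethyl-1,3,2-dioxaborolan-2-yl)phenyl]ethanone | CC(=O)c1cc(B2OC(C)(C)C(C)(C)O2)c(OCc2ccccc2)cc1O
F12 | step 6 | 4-{[7-(benzyloxy)-2-(4-methoxyphenyl)-4-oxo-4H-chromen-6-yl]oxy}benzaldehyde | COc1ccc(-c2cc(=O)c3cc(Oc4ccc(C=O)cc4)c(OCc4ccccc4)cc3o2)cc1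
F13 | step 6 | 7-(benzyloxy)-6-(4-{(E)-3-[4-(benzyloxy)-2-hydroxyphenyl]-3-oxoprop-1-enyl}phenoxy)-2-(4-methoxyphenyl)-4H-chromen-4-one | COc1ccc(-c2cc(=O)c3cc(Oc4ccc(/C=C/C(=O)c5ccc(OCc6ccccc6)cc5O)cc4)c(OCc4ccccc4)cc3o2)cc1
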